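## Structural features

Eriosemaone D is an isoflavone in which ring A (a benzene) is fused through C4a–C8a to ring C (a 4-pyranone), and C3 of ring C is joined by one biaryl bond to C1' of ring B. Ring B is fused at C4'–C5' to a 2,2-dimethyl-2H-pyran, so ring B and this pyran together form a 2,2-dimethyl-2H-chromene bound through its C6, whose C7 hydroxyl is the 2'-hydroxyl beside the biaryl bond. Ring A is a resorcinol: the C5 hydroxyl lies beside the ring fusion and is chelated to the C4 carbonyl, and the C7 hydroxyl is meta to it. The molecule has no stereocentre, so only the position of the chromene double bond has to be preserved. The fragile parts are the chromene alkene (an electron-rich styrene, sensitive to acid, electrophilic oxidants, hydrogenation and short-wavelength light), the three phenols, and the pyranone ring, which is opened by hydroxide or amines. The real difficulty is regiochemical: the linear fusion of the pyran on ring B, a hindered biaryl bond ortho to oxygen, and the 5,7-dioxygenation of ring A beside a ring C that keeps its C2–H. The key step exploits the fact that ring C with C2–H, the C3 aryl group and C4=O is already present in a 5-aryl-4-pyranone, whose C2=C3 bond (the later C8a=C4a) can serve as the vinyl part of a dienylketene. It also exploits the C5-hydroxy/C7-oxy meta pattern of ring A, which is the pattern that a ketene–silyloxyalkyne benzannulation delivers.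

## Logic of the disconnections

21 ⇒ 20. The two aryl O–Si bonds (O7 and O2') are cut. Both masks are the same group, so one fluoride treatment ends the synthesis, and the chelated C5 hydroxyl needs no mask. The gain is that the ring construction may deliver O7 already silylated. The forward step has to be buffered so that neither the polyphenol nor the pyranone is left as a free phenoxide.

20 ⇒ 13 + 16. All of ring A is removed by cutting C4a–C5, C5–C6, C7–C8 and C8–C8a. The cut belongs here because ring A is a resorcinol with its free hydroxyl beside the ring fusion, and because 13 already holds ring C at its final oxidation level and the complete ring B. A tricyclic chromone with two differentiated oxygens is reduced to a monocyclic pyranone and a two-carbon alkyne. The forward step must generate 17 with light that neither the chromene nor the pyranone absorbs, add 16 in the right orientation, and close at C4a.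

13 ⇒ 11. The bond between the acyl carbon and the diazo carbon is cut. Diazoketones come from activated acids, so the precursor is a plain carboxylic acid. The forward step must activate the acid without releasing strong acid and should not need a volatile, explosive diazoalkane.

11 ⇒ 9. No skeletal bond is cut; the side chain on the pyranone goes back from acid to carbinol. The carbinol is native to 7, so carrying it through the coupling saves an esterification and a hydroxide saponification that would threaten the aryl silyl ether and the pyranone ring. The forward oxidation must spare the chromene alkene and the silyl ether.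

9 ⇒ 8 + 6. The biaryl bond (C3–C1' of the target) is cut. This gives two halves of similar size, each made from one commercial compound. The forward step must couple a hindered ortho-silyloxy aryl boron compound with a base-sensitive enol sulfonate in the presence of a free hydroxyl.

8 ⇒ 7. The S–O bond is cut. The enolic hydroxyl of 7 is its only acidic one, so the sulfonylation only has to distinguish it from the primary alcohol.

6 ⇒ 5 ⇒ 4. The C–B bond and then the O–Si bond are cut. The bromine of 4 marks the biaryl carbon, and silylation comes first so that no free phenol meets the borylation. The borylation must leave the alkene and the silyl ether alone.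

4 ⇒ 1 + 2 (through 3). The pyran ring of the chromene is cut at C4–C4a and O1–C2, giving two commercial compounds that are joined in one operation. The forward condensation must take place at C6 of 1 and not at C2 between the two hydroxyls.

16 ⇒ 14 (through 15). The O–Si bond is cut, and 15 arises from 14 by a fragmentation that breaks the ring N–O and C3–C4 bonds. This gives the parent two-carbon oxyanion without handling a gaseous alkyne. The forward step must silylate on oxygen and not on carbon.

## Other disconnections considered

Alternative 1: The cut runs through ring C at C3–C4 and O1–C2.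
- **Pieces:** the ring A acyl donor 2,4,6-triacetoxybenzoyl chloride A2 and the morpholine enamine of the ring B side chain, 4-[(E)-2-(7-methoxymethoxy-2,2-dimethyl-2H-chromen-6-yl)ethenyl]morpholine A3.
- **Forward key step:** the β-carbon of A3 would be acylated by A2. K2CO3 in methanol in the same flask would remove the acetates, and an ortho phenoxide would add to the aminomethylene carbon and expel morpholine. This would close ring C as 5,7-dihydroxy-3-[7-(methoxymethoxy)-2,2-dimethyl-2H-chromen-6-yl]-4H-chromen-4-one A1, and mild acid would then free the last phenol of A1 to give 21.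
- **In its favour:** full convergence, two ring C bonds from one flask, only polar ground-state chemistry (no light, no diazo compound, no palladium), and a symmetric ring A with no regiochemical question.
- **Against it here:** A3 is a hydrolytically fragile enamine whose chain needs a one-carbon homologation on the acid-sensitive chromene. A2 has two ortho acetoxy groups, so C-acylation must compete with acyl transfer to nitrogen and acetate scrambling. The last step exposes the chromene to acid, whereas the chosen plan ends under buffered fluoride.
- **Comparison:** both plans carry the finished chromene throughout. This one makes ring C last from two arenes; the chosen plan grows ring A on a ring C that never has to be closed. The addition–elimination sequence is simpler to run than a photochemical pericyclic cascade, and on equipment and reagent hazard Alternative 1 is the better plan. On step economy it should be equal or shorter. Its weak point, the hindered C-acylation, is a risk of the same order as the photochemical step of the chosen plan.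

Alternative 2: The C3–C1' bond is made by migration and ring C by O1–C2 closure.
- **Precursor:** the 2'-hydroxychalcone (E)-1-[2-hydroxy-4,6-bis(methoxymethoxy)phenyl]-3-[7-(methoxymethoxy)-2,2-dimethylchroman-6-yl]prop-2-en-1-one A4, which would come from a Claisen–Schmidt condensation of two simple arene building blocks.
- **Forward key step:** the trivalent iodine oxidant PhI(OH)OTs in methanol with trimethyl orthoformate would shift ring B of A4 from the β to the α carbon. Acid added to the same flask would close ring C and remove the MOM groups, giving 5,7-dihydroxy-3-(7-hydroxy-2,2-dimethylchroman-6-yl)-4H-chromen-4-one A5, and DDQ would then turn A5 into 21 by introducing the chromene double bond.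
- **In its favour:** the route mirrors the biosynthesis, the electron-rich ring B migrates readily, no transition metal or diazo compound is needed, and chalcone assembly is very reliable. On step count it is equal or better.
- **Against it here:** the oxidant does not tolerate the chromene alkene, so the chroman must be carried and the alkene made last by oxidizing the triphenol A5, where over-oxidation is a concern. The free 2'-hydroxyl of A4 can divert the oxidation towards flavanone or aurone products.
- **Comparison:** it starts from cheaper arenes and equals the chosen plan in convergence. The cationic 1,2-shift is well understood but runs one oxidation level away from the target, whereas the chosen plan holds the chromene at its final level from step 1. The late dehydrogenation is a necessity here; in the chosen plan it is only a reserve.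

Alternative 3: The same benzannulation is turned round to build ring B, with cuts at C1'–C2', C2'–C3', C4'–C5' and C5'–C6'.
- **Precursor:** the enone diazoketone (E)-4-[5,7-bis(methoxymethoxy)-4-oxo-4H-chromen-3-yl]-1-diazobut-3-en-2-one A6, which would be reached by olefination at C3 of a preformed chromone.
- **Forward key step:** photochemical Wolff rearrangement of A6, addition of the resulting ketene to 16, cyclobutenone opening and six-electron closure at the alkene carbon that bears the chromone would give 3-[2-hydroxy-4-(triisopropylsilyloxy)phenyl]-5,7-bis(methoxymethoxy)-4H-chromen-4-one A7.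
- **In its favour:** the 2π partner is a simple acyclic alkene, so the electrocyclization costs no heteroaromatic stabilization; on that count it is equal or better than closure onto a pyranone. Ring A and ring C come from stock chromone chemistry, and the same alkyne polarization fixes the ring B oxygen pattern.
- **Against it here:** A7 still lacks the dimethylpyran ring. Fusing it later onto ring B reopens the choice between C5' (linear) and C3' (angular) on an advanced intermediate. A6 combines a diazo group with two Michael acceptors and a photoisomerizable enone. More steps follow the key step (desilylation, pyran annulation, MOM removal in acid).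
- **Comparison:** the reaction class and its regiochemical logic are the same in both plans. The chosen plan settles the ring B regiochemistry in its first step on cheap material and needs one step after the key step. Alternative 3 has the easier electrocyclization but the longer and less certain endgame.

Key step: step 9

Remark (assumption): 3-phenylisoxazole 14 is taken as a purchasable building block.
Remark (assumption): the enal condensation of step 1 is taken to occur mainly at C6 of 1, the activated position that is not flanked by two substituents, as in other electrophilic substitutions of 4-haloresorcinols; the doubly ortho-activated C2 is the competing site.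

## Route

Step 1
Reactants: 1 4-bromoresorcinol (4-bromobenzene-1,3-diol); 2 prenal (3-methylbut-2-enal)
Product: 4 6-bromo-2,2-dimethyl-2H-chromen-7-ol, via quinone methide 3 (not isolated)
Conditions: ethylenediammonium diacetate (20 mol %), xylene, 140 °C
Reagents that add atoms: none
Why: Amine-catalysed Knoevenagel-type condensation of the enal at C6 of 1 (ortho to one hydroxyl, para to the other) and loss of water give 3, which closes by oxa-6π-electrocyclization (formal [3+3] chromene annulation); the bromine blocks C4 and marks the later biaryl carbon.

Step 2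
Reactants: 4 6-bromo-2,2-dimethyl-2H-chromen-7-ol
Product: 5 [(6-bromo-2,2-dimethyl-2H-chromen-7-yl)oxy]tri(propan-2-yl)silane
Conditions: i-Pr3SiCl, imidazole, DMF, rt
Reagents that add atoms: chlorotri(propan-2-yl)silane, CC(C)[Si](Cl)(C(C)C)C(C)C
Why: Standard imidazole-mediated silylation of a phenol; the bulky silyl ether should survive borylation, phosphate base and the oxidation, and it is the same group that the alkyne later puts on O7, so both fall together at the end.

Step 3
Reactants: 5 [(6-bromo-2,2-dimethyl-2H-chromen-7-yl)oxy]tri(propan-2-yl)silane
Product: 6 {[2,2-dimethyl-6-(4,4,5,5-tetramethyl-1,3,2-dioxaborolan-2-yl)-2H-chromen-7-yl]oxy}tri(propan-2-yl)silane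
Conditions: B2pin2, PdCl2(dppf) (5 mol %), KOAc, 1,4-dioxane, 90 °C
Reagents that add atoms: bis(pinacolato)diboron, CC1(C)OB(OC1(C)C)B1OC(C)(C)C(C)(C)O1
Why: Miyaura borylation of an aryl bromide; the weak acetate base leaves the aryl silyl ether and the alkene alone, and no ortho-lithiated aryl silyl ether, in which oxygen-to-carbon silyl migration is possible on warming, has to be made.

Step 4
Reactants: 7 kojic acid (5-hydroxy-2-(hydroxymethyl)-4H-pyran-4-one)
Product: 8 6-(hydroxymethyl)-4-oxo-4H-pyran-3-yl trifluoromethanesulfonate
Conditions: PhNTf2, Et3N, DMF, 0 °C → rt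
Reagents that add atoms: N-phenylbis(trifluoromethanesulfonimide), O=S(=O)(N(c1ccccc1)S(=O)(=O)C(F)(F)F)C(F)(F)F
Why: The enolic hydroxyl (pKa about 8) is deprotonated by the amine and O-sulfonylated by the mild triflimide, which does not react with the neutral primary alcohol; chemoselective enol triflate formation.

Step 5
Reactants: 8 6-(hydroxymethyl)-4-oxo-4H-pyran-3-yl trifluoromethanesulfonate; 6 {[2,2-dimethyl-6-(4,4,5,5-tetramethyl-1,3,2-dioxaborolan-2-yl)-2H-chromen-7-yl]oxy}tri(propan-2-yl)silane
Product: 9 5-{2,2-dimethyl-7-[tri(propan-2-yl)silyloxy]-2H-chromen-6-yl}-2-(hydroxymethyl)-4H-pyran-4-one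
Conditions: Pd(OAc)2 (5 mol %), SPhos (10 mol %), K3PO4, THF/H2O (10:1), 60 °C
Reagents that add atoms: none
Why: Suzuki–Miyaura coupling; the electron-poor enol triflate should add readily to zerovalent palladium, the biaryl dialkylphosphine ligand suits ortho-substituted boronates, and phosphate is mild enough for the triflate, the aryl silyl ether and the pyranone.

Step 6
Reactants: 9 5-{2,2-dimethyl-7-[tri(propan-2-yl)silyloxy]-2H-chromen-6-yl}-2-(hydroxymethyl)-4H-pyran-4-one
Product: 11 5-{2,2-dimethyl-7-[tri(propan-2-yl)silyloxy]-2H-chromen-6-yl}-4-oxo-4H-pyran-2-carboxylic acid, via aldehyde 10 (not isolated)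
Conditions: TEMPO (20 mol %), PhI(OAc)2 (2.2 equiv), MeCN/H2O (1:1), rt
Reagents that add atoms: water, O
Why: Oxoammonium-mediated oxidation takes the primary alcohol to 10, whose hydrate (the formyl group on the pyranone is strongly electrophilic) is oxidized on to the acid; the near-neutral medium should spare the chromene alkene and the silyl ether, and no ester or saponification is needed.

Step 7
Reactants: 11 5-{2,2-dimethyl-7-[tri(propan-2-yl)silyloxy]-2H-chromen-6-yl}-4-oxo-4H-pyran-2-carboxylic acid
Product: 13 2-(diazoacetyl)-5-{2,2-dimethyl-7-[tri(propan-2-yl)silyloxy]-2H-chromen-6-yl}-4H-pyran-4-one, via mixed anhydride 12 (not isolated)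
Conditions: ClCO2Et, Et3N, THF, −15 °C; then Me3SiCHN2 (2 equiv), MeCN, 0 °C → rt
Reagents that add atoms: (trimethylsilyl)diazomethane, C[Si](C)(C)C=[N+]=[N-]
Why: Arndt–Eistert-type acylation: the diazo carbon attacks the acyl carbon of 12 and the expelled ethyl carbonate removes the silyl group; no HCl is formed, the non-explosive silyl reagent stands in for diazomethane, and its bulk disfavours dipolar addition to the pyranone (ethyl chloroformate leaves atoms only in 12).

Step 8
Reactants: 14 3-phenylisoxazole (3-phenyl-1,2-oxazole)
Product: 16 (triisopropylsilyloxy)ethyne [ethynyloxytri(propan-2-yl)silane], via lithium ethynolate 15 (not isolated)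
Conditions: LiN(i-Pr)2, THF, −78 °C; then i-Pr3SiOTf, −78 → 0 °C
Reagents that add atoms: tri(propan-2-yl)silyl trifluoromethanesulfonate, CC(C)[Si](OS(=O)(=O)C(F)(F)F)(C(C)C)C(C)C
Why: Deprotonation at C5 of a 5-unsubstituted 3-arylisoxazole triggers ring fragmentation into benzonitrile and 15 (base cleavage of isoxazoles); the hard, bulky silyl triflate should silylate the ambident ynolate on oxygen, and the non-polar ynol ether is separated from benzonitrile on amine-deactivated silica.

Step 9
Reactants: 13 2-(diazoacetyl)-5-{2,2-dimethyl-7-[tri(propan-2-yl)silyloxy]-2H-chromen-6-yl}-4H-pyran-4-one; 16 (triisopropylsilyloxy)ethyne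
Product: 20 3-{2,2-dimethyl-7-[tri(propan-2-yl)silyloxy]-2H-chromen-6-yl}-5-hydroxy-7-[tri(propan-2-yl)silyloxy]-4H-chromen-4-one, via ketene 17 (not isolated), via cyclobutenone 18 (not isolated), via dienylketene 19 (not isolated)
Conditions: 16 (2.5 equiv), hν (400–450 nm LEDs), ClCH2CH2Cl, argon, rt; then 80 °C
Reagents that add atoms: none
Why: Light in the long-wavelength band of the diazoketone expels N2 from 13 and the pyranon-2-yl group shifts from the acyl carbon to the former diazo carbon (Wolff rearrangement, new C8–C8a bond), giving ketene 17. The electron-rich CH carbon of 16 bonds to the ketene carbonyl carbon and the silyloxy-bearing carbon closes onto the ketene CH carbon, a polar [2+2] cycloaddition that forms C5–C6 and C7–C8 and gives 3-silyloxycyclobutenone 18. At 80 °C strain drives the conrotatory four-electron opening of 18 to dienylketene 19 (reversible, so the isomer with the pyranone cis to the ketene is drained), and a disrotatory six-electron electrocyclization joins the ketene carbon to the pyranone carbon next to the carbonyl (C4a–C5); enolization of the doubly activated C4a–H then gives the phenol. Ring A is closed as a six-membered carbocycle by this 6π-electrocyclization, and the four-membered ring of 18 is only transient. The closest known reaction type is the diazoketone (second-generation) form of the Danheiser benzannulation with silyloxyalkynes, established for aryl and heteroaryl diazoketones. No stereocentre is created: the stereogenic carbon of 18 becomes aromatic C8. The step needs three selectivities: orientation of the cycloaddition, secured by the polarization of 16, which places silyloxy meta to the new hydroxyl; a single closure site, secured because the other neighbour of C8a is the ring oxygen; and preference for 16 over the chromene alkene, secured by the far higher nucleophilicity of the ynol ether used in excess, while the long wavelength keeps the chromene and pyranone chromophores unexcited and the chelated C5 hydroxyl is too poor a nucleophile to intercept 17.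

Step 10
Reactants: 20 3-{2,2-dimethyl-7-[tri(propan-2-yl)silyloxy]-2H-chromen-6-yl}-5-hydroxy-7-[tri(propan-2-yl)silyloxy]-4H-chromen-4-one
Product: 21 eriosemaone D
Conditions: Bu4NF, AcOH, THF, 0 °C → rt
Reagents that add atoms: none
Why: Fluoride cleaves both aryl Si–O bonds (silyl ether deprotection); acetic acid protonates the phenoxides as they form, so the chromone ring and the chromene are not left in a basic medium.

## Compound list

1 | 4-bromoresorcinol (4-bromobenzene-1,3-diol) | Oc1ccc(Br)c(O)c1 | starting material
2 | prenal (3-methylbut-2-enal) | CC(C)=CC=O | starting material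
3 | 4-bromo-3-hydroxy-6-(3-methylbut-2-en-1-ylidene)cyclohexa-2,4-dien-1-one (quinone methide, geometry that cyclizes) | CC(C)=C\C=C1/C(=O)C=C(O)C(Br)=C1 | intermediate (not isolated)
4 | 6-bromo-2,2-dimethyl-2H-chromen-7-ol | CC1(C)C=Cc2cc(Br)c(O)cc2O1 | intermediate
5 | [(6-bromo-2,2-dimethyl-2H-chromen-7-yl)oxy]tri(propan-2-yl)silane | CC1(C)C=Cc2cc(Br)c(O[Si](C(C)C)(C(C)C)C(C)C)cc2O1 | intermediate
6 | {[2,2-dimethyl-6-(4,4,5,5-tetramethyl-1,3,2-dioxaborolan-2-yl)-2H-chromen-7-yl]oxy}tri(propan-2-yl)silane | CC1(C)C=Cc2cc(B3OC(C)(C)C(C)(C)O3)c(O[Si](C(C)C)(C(C)C)C(C)C)cc2O1 | intermediate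
7 | kojic acid (5-hydroxy-2-(hydroxymethyl)-4H-pyran-4-one) | OCc1cc(=O)c(O)co1 | starting material
8 | 6-(hydroxymethyl)-4-oxo-4H-pyran-3-yl trifluoromethanesulfonate | OCc1cc(=O)c(OS(=O)(=O)C(F)(F)F)co1 | intermediate
9 | 5-{2,2-dimethyl-7-[tri(propan-2-yl)silyloxy]-2H-chromen-6-yl}-2-(hydroxymethyl)-4H-pyran-4-one | OCc1cc(=O)c(-c2cc3C=CC(C)(C)Oc3cc2O[Si](C(C)C)(C(C)C)C(C)C)co1 | intermediate
10 | 5-{2,2-dimethyl-7-[tri(propan-2-yl)silyloxy]-2H-chromen-6-yl}-4-oxo-4H-pyran-2-carbaldehyde | O=Cc1cc(=O)c(-c2cc3C=CC(C)(C)Oc3cc2O[Si](C(C)C)(C(C)C)C(C)C)co1 | intermediate (not isolated)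
11 | 5-{2,2-dimethyl-7-[tri(propan-2-yl)silyloxy]-2H-chromen-6-yl}-4-oxo-4H-pyran-2-carboxylic acid | OC(=O)c1cc(=O)c(-c2cc3C=CC(C)(C)Oc3cc2O[Si](C(C)C)(C(C)C)C(C)C)co1 | intermediate
12 | ethyl carbonic anhydride of acid 11 | CCOC(=O)OC(=O)c1cc(=O)c(-c2cc3C=CC(C)(C)Oc3cc2O[Si](C(C)C)(C(C)C)C(C)C)co1 | intermediate (not isolated)
13 | 2-(diazoacetyl)-5-{2,2-dimethyl-7-[tri(propan-2-yl)silyloxy]-2H-chromen-6-yl}-4H-pyran-4-one | [N-]=[N+]=CC(=O)c1cc(=O)c(-c2cc3C=CC(C)(C)Oc3cc2O[Si](C(C)C)(C(C)C)C(C)C)co1 | intermediate
14 | 3-phenylisoxazole (3-phenyl-1,2-oxazole) | c1ccc(cc1)-c1ccon1 | starting material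
15 | lithium ethynolate | [Li+].[O-]C#C | intermediate (not isolated)
16 | (triisopropylsilyloxy)ethyne | C#CO[Si](C(C)C)(C(C)C)C(C)C | intermediate
17 | 5-{2,2-dimethyl-7-[tri(propan-2-yl)silyloxy]-2H-chromen-6-yl}-2-(2-oxoethenyl)-4H-pyran-4-one (ketene) | O=C=Cc1cc(=O)c(-c2cc3C=CC(C)(C)Oc3cc2O[Si](C(C)C)(C(C)C)C(C)C)co1 | intermediate (not isolated)
18 | 4-(5-{2,2-dimethyl-7-[tri(propan-2-yl)silyloxy]-2H-chromen-6-yl}-4-oxo-4H-pyran-2-yl)-3-[tri(propan-2-yl)silyloxy]cyclobut-2-en-1-one (racemic) | O=C1C=C(O[Si](C(C)C)(C(C)C)C(C)C)C1c1cc(=O)c(-c2cc3C=CC(C)(C)Oc3cc2O[Si](C(C)C)(C(C)C)C(C)C)co1 | intermediate (not isolated)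
19 | 5-{2,2-dimethyl-7-[tri(propan-2-yl)silyloxy]-2H-chromen-6-yl}-2-{(1E)-4-oxo-2-[tri(propan-2-yl)silyloxy]buta-1,3-dien-1-yl}-4H-pyran-4-one (dienylketene) | O=C=C/C(O[Si](C(C)C)(C(C)C)C(C)C)=C\c1cc(=O)c(-c2cc3C=CC(C)(C)Oc3cc2O[Si](C(C)C)(C(C)C)C(C)C)co1 | intermediate (not isolated)
20 | 3-{2,2-dimethyl-7-[tri(propan-2-yl)silyloxy]-2H-chromen-6-yl}-5-hydroxy-7-[tri(propan-2-yl)silyloxy]-4H-chromen-4-one | CC(C)[Si](Oc1cc(O)c2c(c1)occ(-c1cc3C=CC(C)(C)Oc3cc1O[Si](C(C)C)(C(C)C)C(C)C)c2=O)(C(C)C)C(C)C | intermediate
21 | eriosemaone D (5,7-dihydroxy-3-(7-hydroxy-2,2-dimethyl-2H-chromen-6-yl)-4H-chromen-4-one) | CC1(C)C=Cc2cc(-c3coc4cc(O)cc(O)c4c3=O)c(O)cc2O1 | target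

## Step count and least certain steps

Total: 10 steps. Longest linear sequence: 8 steps (1, 2, 3, 5, 6, 7, 9, 10). The pyranone branch (step 4) and the alkyne branch (step 8) join it at steps 5 and 9.

Step 9 (key step). The most likely failure is photodegradation of the chromene through its light-induced electrocyclic ring opening, or competing photochemistry of the pyranone, since only the diazoketone is meant to absorb. Ketene 17 could also be lost to dimerization or acylation if the cycloaddition is slow. The fallback carries the saturated chroman and makes the alkene afterwards; it sets out from 11 and comes back at 20. Hydrogenation of 11 (H2, 1 atm, Pd/C, EtOAc, rt, stopped after one equivalent) would saturate the styrene-type double bond, which should react well before the pyranone ring, and give the chroman acid F1, that is 5-{2,2-dimethyl-7-[tri(propan-2-yl)silyloxy]-3,4-dihydro-2H-chromen-6-yl}-4-oxo-4H-pyran-2-carboxylic acid. As in step 7, its ethyl carbonic anhydride F2 would be converted with Me3SiCHN2 into the chroman diazoketone F3. Irradiation of F3 with 16 and heating as in step 9 would lead through the chroman ketene F4, the chroman cyclobutenone F5 and the chroman dienylketene F6 to the chroman benzannulation product F7, the 3,4-dihydro analogue of 20. DDQ in dioxane at reflux would then abstract hydride from the benzylic C4 of the chroman in F7, which is activated by the para silyloxy group and the ortho ring oxygen; loss of the C3 proton gives 20.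

Step 8. The most likely failures are silylation of the ambident ynolate on carbon (which leads to a silylketene), consumption of the ynolate by the benzonitrile formed beside it, and loss of the volatile, acid-sensitive ynol ether on isolation. The fallback makes the O–Si bond at an enolate and the triple bond last. It does not pass through 14 or 15: it sets out from commercial ethyl formate and dibromomethane, which take the place of 14, and comes back at 16. Dibromomethane and LiN(i-Pr)2 in THF at −78 °C would give (dibromomethyl)lithium F8, which adds to ethyl formate; loss of ethoxide and deprotonation by a second equivalent of the amide would give lithium 2,2-dibromoethenolate F9, as in the first stage of a Kowalski homologation. O-Silylation of this enolate with i-Pr3SiOTf would give the dibromovinyl silyl ether F10, [(2,2-dibromoethenyl)oxy]tri(propan-2-yl)silane. n-BuLi (2 equiv, −78 °C) would then effect bromine–lithium exchange, 1,2-hydrogen shift with loss of bromide (Fritsch–Buttenberg–Wiechell rearrangement, as in the second stage of a Corey–Fuchs alkyne synthesis) and deprotonation of the new alkyne to the lithium silyloxyacetylide F11, and cold aqueous NH4Cl would protonate F11 to 16.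

Step 1. The most likely failure is poor regioselectivity: condensation at C2 of 1, the doubly ortho-activated position between the two hydroxyls, would lead to angular chromenes. The fallback fixes the regiochemistry by acylation; it sets out from 1 and comes back at 4. Friedel–Crafts acylation of 1 with 3-methylbut-2-enoic acid in P2O5/MeSO3H at 70 °C, which avoids the crowded position between the hydroxyls, followed in the same flask by oxa-Michael closure, would give the chromanone F12, 6-bromo-7-hydroxy-2,2-dimethyl-2,3-dihydro-4H-chromen-4-one. Excess NaBH4 in MeOH/THF would reduce F12 to the chromanol F13, and acid-catalysed dehydration of F13 (p-TsOH, toluene, 80 °C) would give 4.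

Step 5. The most likely failures are protodeboronation of the hindered, electron-rich boronate before transmetalation and base-induced S–O cleavage of the triflate. The fallback is a base-free Negishi coupling; it sets out from 5 and comes back at 9. Bromine–lithium exchange on 5 (n-BuLi, THF, −78 °C) would give the aryllithium F14, which at this temperature and with the bulky silyl group should not yet undergo oxygen-to-carbon silyl migration and is trapped at once with ZnCl2 as the arylzinc chloride F15. Slow addition of F15 to 8 with Pd(OAc)2/SPhos in THF at rt should give 9, since cross-coupling outruns protonolysis of arylzinc halides by an alcohol.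

Step 6. The most likely failure is attack of the oxoammonium or iodine oxidant on the electron-rich chromene, or stalling at the aldehyde hydrate. The fallback oxidizes before the coupling; it sets out from 8 and comes back at 11. The same TEMPO/PhI(OAc)2 oxidation, now on a substrate without alkene or electron-rich arene, would pass through the triflate aldehyde F16 to the triflate acid F17, 4-oxo-5-(trifluoromethanesulfonyloxy)-4H-pyran-2-carboxylic acid. Suzuki–Miyaura coupling of F17, as its potassium carboxylate, with 6 (one more equivalent of K3PO4) would give 11 after mild acidification.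

## Further compounds

F1 | step 9 | 5-{2,2-dimethyl-7-[tri(propan-2-yl)silyloxy]-3,4-dihydro-2H-chromen-6-yl}-4-oxo-4H-pyran-2-carboxylic acid | OC(=O)c1cc(=O)c(-c2cc3CCC(C)(C)Oc3cc2O[Si](C(C)C)(C(C)C)C(C)C)co1
F2 | step 9 | ethyl carbonic anhydride of F1 | CCOC(=O)OC(=O)c1cc(=O)c(-c2cc3CCC(C)(C)Oc3cc2O[Si](C(C)C)(C(C)C)C(C)C)co1
F3 | step 9 | 2-(diazoacetyl)-5-{2,2-dimethyl-7-[tri(propan-2-yl)silyloxy]-3,4-dihydro-2H-chromen-6-yl}-4H-pyran-4-one | [N-]=[N+]=CC(=O)c1cc(=O)c(-c2cc3CCC(C)(C)Oc3cc2O[Si](C(C)C)(C(C)C)C(C)C)co1
F4 | step 9 | 5-{2,2-dimethyl-7-[tri(propan-2-yl)silyloxy]-3,4-dihydro-2H-chromen-6-yl}-2-(2-oxoethenyl)-4H-pyran-4-one | O=C=Cc1cc(=O)c(-c2cc3CCC(C)(C)Oc3cc2O[Si](C(C)C)(C(C)C)C(C)C)co1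
F5 | step 9 | 4-(5-{2,2-dimethyl-7-[tri(propan-2-yl)silyloxy]-3,4-dihydro-2H-chromen-6-yl}-4-oxo-4H-pyran-2-yl)-3-[tri(propan-2-yl)silyloxy]cyclobut-2-en-1-one (racemic) | O=C1C=C(O[Si](C(C)C)(C(C)C)C(C)C)C1c1cc(=O)c(-c2cc3CCC(C)(C)Oc3cc2O[Si](C(C)C)(C(C)C)C(C)C)co1
F6 | step 9 | 5-{2,2-dimethyl-7-[tri(propan-2-yl)silyloxy]-3,4-dihydro-2H-chromen-6-yl}-2-{(1E)-4-oxo-2-[tri(propan-2-yl)silyloxy]buta-1,3-dien-1-yl}-4H-pyran-4-one | O=C=C/C(O[Si](C(C)C)(C(C)C)C(C)C)=C\c1cc(=O)c(-c2cc3CCC(C)(C)Oc3cc2O[Si](C(C)C)(C(C)C)C(C)C)co1
F7 | step 9 | 3-{2,2-dimethyl-7-[tri(propan-2-yl)silyloxy]-3,4-dihydro-2H-chromen-6-yl}-5-hydroxy-7-[tri(propan-2-yl)silyloxy]-4H-chromen-4-one | CC(C)[Si](Oc1cc(O)c2c(c1)occ(-c1cc3CCC(C)(C)Oc3cc1O[Si](C(C)C)(C(C)C)C(C)C)c2=O)(C(C)C)C(C)C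
F8 | step 8 | (dibromomethyl)lithium | [Li]C(Br)Br
F9 | step 8 | lithium 2,2-dibromoethen-1-olate | [Li+].[O-]C=C(Br)Br
F10 | step 8 | [(2,2-dibromoethenyl)oxy]tri(propan-2-yl)silane | BrC(Br)=CO[Si](C(C)C)(C(C)C)C(C)C
F11 | step 8 | lithium [tri(propan-2-yl)silyloxy]acetylide | [Li]C#CO[Si](C(C)C)(C(C)C)C(C)C
F12 | step 1 | 6-bromo-7-hydroxy-2,2-dimethyl-2,3-dihydro-4H-chromen-4-one | CC1(C)CC(=O)c2cc(Br)c(O)cc2O1
F13 | step 1 | 6-bromo-2,2-dimethyl-3,4-dihydro-2H-chromene-4,7-diol (racemic) | CC1(C)CC(O)c2cc(Br)c(O)cc2O1
F14 | step 5 | {2,2-dimethyl-7-[tri(propan-2-yl)silyloxy]-2H-chromen-6-yl}lithium | [Li]c1cc2C=CC(C)(C)Oc2cc1O[Si](C(C)C)(C(C)C)C(C)C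
F15 | step 5 | chloro{2,2-dimethyl-7-[tri(propan-2-yl)silyloxy]-2H-chromen-6-yl}zinc | Cl[Zn]c1cc2C=CC(C)(C)Oc2cc1O[Si](C(C)C)(C(C)C)C(C)C
F16 | step 6 | 6-formyl-4-oxo-4H-pyran-3-yl trifluoromethanesulfonate | O=Cc1cc(=O)c(OS(=O)(=O)C(F)(F)F)co1
F17 | step 6 | 4-oxo-5-(trifluoromethanesulfonyloxy)-4H-pyran-2-carboxylic acid | OC(=O)c1cc(=O)c(OS(=O)(=O)C(F)(F)F)co1
A1 | alternative 1 | 5,7-dihydroxy-3-[7-(methoxymethoxy)-2,2-dimethyl-2H-chromen-6-yl]-4H-chromen-4-one | O=c1c(-c2cc3C=CC(C)(C)Oc3cc2OCOC)coc2cc(O)cc(O)c12
A2 | alternative 1 | 2,4,6-triacetoxybenzoyl chloride | CC(=O)Oc1cc(OC(C)=O)c(C(Cl)=O)c(OC(C)=O)c1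
A3 | alternative 1 | 4-[(E)-2-(7-methoxymethoxy-2,2-dimethyl-2H-chromen-6-yl)ethenyl]morpholine | COCOc1cc2OC(C)(C)C=Cc2cc1/C=C/N1CCOCC1
A4 | alternative 2 | (E)-1-[2-hydroxy-4,6-bis(methoxymethoxy)phenyl]-3-[7-(methoxymethoxy)-2,2-dimethylchroman-6-yl]prop-2-en-1-one | COCOc1cc(O)c(C(=O)/C=C/c2cc3CCC(C)(C)Oc3cc2OCOC)c(OCOC)c1
A5 | alternative 2 | 5,7-dihydroxy-3-(7-hydroxy-2,2-dimethylchroman-6-yl)-4H-chromen-4-one | CC1(C)CCc2cc(-c3coc4cc(O)cc(O)c4c3=O)c(O)cc2O1
A6 | alternative 3 | (E)-4-[5,7-bis(methoxymethoxy)-4-oxo-4H-chromen-3-yl]-1-diazobut-3-en-2-one | [N-]=[N+]=CC(=O)/C=C/c1coc2cc(OCOC)cc(OCOC)c2c1=O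
A7 | alternative 3 | 3-[2-hydroxy-4-(triisopropylsilyloxy)phenyl]-5,7-bis(methoxymethoxy)-4H-chromen-4-one | O=c1c(-c2ccc(O[Si](C(C)C)(C(C)C)C(C)C)cc2O)coc2cc(OCOC)cc(OCOC)c12
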